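**Retrosynthetic overview**
- 19 ⇒ twofold-symmetric tetraol 13, which needs only one of its two equivalent 7-OH groups methylated. A lipase (serine hydrolase) breaks the symmetry by removing one exposed 7-acetate from tetraacetate 15. O-methylation and deacetylation follow.
- 13 ⇒ C3–C3'' disconnection: silicon-tethered oxidative coupling of two identical (2S)-flavanone enol ethers (11 → 12). C3 and C3'' are set anti to the 2-aryl groups.
- (2S)-Flavanone 8 ⇒ C2–aryl disconnection: Rh-catalysed asymmetric 1,4-addition of 7 to chromone 6 sets the first stereocentre. Then 6 ⇒ enaminone 5 ⇒ dibenzyl ether 3 ⇒ 1.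
- Ring order: ring A is bought, ring C is closed in step 3, ring B is attached in step 4, and the two flavanones are joined in step 6.

Assumption: by the usual face-selection model for cyclic enones, the (S)-biaryl diphosphine gives the 2S flavanone. The sign is checked on 8 by chiral HPLC and circular dichroism, and the ligand antipode is used if it proves opposite.

**Step 1**
Reactants: 1 2',4',6'-trihydroxyacetophenone; 2 benzyl bromide
Product: 3 1-[2,4-bis(benzyloxy)-6-hydroxyphenyl]ethan-1-one
Conditions: 2 (2.1 equiv), K2CO3 (2.2 equiv), DMF, 60 °C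
Reagents that add atoms: benzyl bromide (2), BrCc1ccccc1
Why: In this Williamson ether synthesis the third OH is hydrogen-bonded to the acetyl C=O and stays free for the later ring closure.

**Step 2**
Reactants: 3 1-[2,4-bis(benzyloxy)-6-hydroxyphenyl]ethan-1-one; 4 N,N-dimethylformamide dimethyl acetal
Product: 5 (E)-1-[2,4-bis(benzyloxy)-6-hydroxyphenyl]-3-(dimethylamino)prop-2-en-1-one
Conditions: 4 (2 equiv), toluene, 95 °C
Reagents that add atoms: N,N-dimethylformamide dimethyl acetal (4), COC(OC)N(C)C
Why: Enaminone condensation of the methyl ketone with the amide acetal installs the one carbon that becomes C2, and the chelated phenol is not methylated.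

**Step 3**
Reactants: 5 (E)-enaminone
Product: 6 5,7-bis(benzyloxy)-4H-chromen-4-one
Conditions: conc. aq HCl, CH2Cl2, 40 °C
Reagents that add atoms: none
Why: Acid-promoted addition–elimination (intramolecular oxa-Michael addition of the phenol, then loss of dimethylamine) closes ring C, and the benzyl ethers tolerate the short biphasic acid treatment.

**Step 4**
Reactants: 6 5,7-bis(benzyloxy)-4H-chromen-4-one; 7 4-methoxyphenylboronic acid
Product: 8 (2S)-5,7-bis(benzyloxy)-2-(4-methoxyphenyl)chroman-4-one
Conditions: [RhCl(C2H4)2]2 (2.5 mol %), (S)-MeO-F12-BIPHEP [(S)-2,2'-bis{bis(3,4,5-trifluorophenyl)phosphino}-6,6'-dimethoxybiphenyl] (5.5 mol %), KOH (10 mol %), 7 (2.5 equiv, in portions), CH2Cl2–H2O 10:1, 25–35 °C; recrystallise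
Reagents that add atoms: 4-methoxyphenylboronic acid (7), COc1ccc(B(O)O)cc1
Why: In this Hayashi–Miyaura asymmetric conjugate addition the aryl–rhodium complex of the electron-poor chiral diphosphine inserts into one face of C2=C3 and water protonates the rhodium enolate, which sets C2 as S (typically ≥97% ee on 5,7-dialkoxychromones) under near-neutral conditions that do not open the pyranone.

**Step 5**
Reactants: 8 (2S)-flavanone (2 equiv); 9 diisopropylsilyl bis(trifluoromethanesulfonate)
Product: 11 bis{[(2S)-5,7-bis(benzyloxy)-2-(4-methoxyphenyl)-2H-chromen-4-yl]oxy}di(propan-2-yl)silane, via mono-enol silyl triflate 10 (not isolated)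
Conditions: 9 (0.50 equiv), Et3N (1.5 equiv per 8), CH2Cl2, 0 °C → rt; quick filtration through Et3N-deactivated silica
Reagents that add atoms: diisopropylsilyl bis(trifluoromethanesulfonate) (9), CC(C)[Si](OS(=O)(=O)C(F)(F)F)(OS(=O)(=O)C(F)(F)F)C(C)C
Why: Soft enolisation (silyl enol ether formation with silyl triflate and amine) avoids a free enolate, so there is no retro-oxa-Michael ring opening and C2 stays S while 10 takes up the second flavanone.

**Step 6**
Reactants: 11 silyl bis-enol ether
Product: 12 (2S,3R,2''S,3''R)-5,7,5'',7''-tetrakis(benzyloxy)-4',4'''-dimethoxy-3,3''-biflavanone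
Conditions: (NH4)2Ce(NO3)6 (2.2 equiv), NaHCO3 (4.5 equiv), MeCN–EtCN–CH2Cl2, −30 → −10 °C
Reagents that add atoms: none
Why: In this silicon-tethered oxidative enol ether coupling, one-electron oxidation by tetravalent cerium gives a radical cation that the second enol ether captures within a seven-membered ring; each new bond terminus forms anti to the neighbouring 2-aryl group (2,3-trans), so two 2S halves give 3R,3''R, and tethered S/R pairs end up as a separable diastereomer, which raises the ee.

**Step 7**
Reactants: 12 tetrabenzyl biflavanone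
Product: 13 (2S,3R,2''S,3''R)-5,7,5'',7''-tetrahydroxy-4',4'''-dimethoxy-3,3''-biflavanone
Conditions: H2 (1 atm), 10% Pd/C, EtOAc–THF, rt
Reagents that add atoms: none
Why: Neutral catalytic hydrogenolysis removes the four O-benzyl groups and leaves the methyl ethers, the aryl ketones, the cyclic C2–O bonds and all four stereocentres untouched.

**Step 8**
Reactants: 13 tetraol; 14 acetic anhydride
Product: 15 (2S,3R,2''S,3''R)-5,7,5'',7''-tetraacetoxy-4',4'''-dimethoxy-3,3''-biflavanone
Conditions: 14 (12 equiv), pyridine, rt, 24 h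
Reagents that add atoms: acetic anhydride (14), CC(=O)OC(C)=O
Why: Exhaustive O-acetylation in pyridine at room temperature also caps the chelated 5-OH groups without chalcone formation or epimerisation.

**Step 9**
Reactants: 15 tetraacetate
Product: 16 (2S,3R,2''S,3''R)-5,7,5''-triacetoxy-7''-hydroxy-4',4'''-dimethoxy-3,3''-biflavanone
Conditions: lipase (triacylglycerol lipase, serine hydrolase class; immobilised Burkholderia cepacia lipase), 1-butanol (5 equiv), THF–MTBE, 40 °C, HPLC control, stopped at about 50–60% conversion; recovered 15 and the 7,7''-diol are re-acetylated as in step 8 and recycled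
Reagents that add atoms: none
Why: Lipase-catalysed regioselective alcoholysis (transesterification) reaches the exposed 7-acetates but not the 5-acetates shielded by the C4 carbonyl; because the two 7-acetates are homotopic, the first cleavage gives one compound, and no stereocentre is affected at neutral pH.

**Step 10**
Reactants: 16 monophenol triacetate; 17 methanol
Product: 18 (2S,3R,2''S,3''R)-5,7,5''-triacetoxy-7'',4',4'''-trimethoxy-3,3''-biflavanone
Conditions: 17 (3 equiv), PPh3 (1.5 equiv), DIAD (1.5 equiv), THF, 0 °C → rt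
Reagents that add atoms: methanol (17), CO
Why: In this Mitsunobu etherification the acidic 7''-phenol is methylated under neutral conditions, so the aryl acetates and the base-sensitive flavanone rings survive.

**Step 11**
Reactants: 18 methyl ether triacetate
Product: 19 Ruixianglangdusu B, (2S,3R,2''S,3''R)-5,7,5''-trihydroxy-7'',4',4'''-trimethoxy-3,3''-biflavanone
Conditions: HCl (cat., methanolic), MeOH–CH2Cl2, rt
Reagents that add atoms: none
Why: Acid-catalysed transesterification (methanolysis) frees the three phenols without base, so no retro-oxa-Michael opening occurs, and the trans,trans arrangement is in any case the thermodynamic one.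

**Compound list**
1 | 2',4',6'-trihydroxyacetophenone | CC(=O)c1c(O)cc(O)cc1O | starting material
2 | benzyl bromide | BrCc1ccccc1 | starting material
3 | 1-[2,4-bis(benzyloxy)-6-hydroxyphenyl]ethan-1-one | CC(=O)c1c(O)cc(OCc2ccccc2)cc1OCc1ccccc1 | intermediate
4 | N,N-dimethylformamide dimethyl acetal | COC(OC)N(C)C | starting material
5 | (E)-1-[2,4-bis(benzyloxy)-6-hydroxyphenyl]-3-(dimethylamino)prop-2-en-1-one | CN(C)/C=C/C(=O)c1c(O)cc(OCc2ccccc2)cc1OCc1ccccc1 | intermediate
6 | 5,7-bis(benzyloxy)-4H-chromen-4-one | O=c1ccoc2cc(OCc3ccccc3)cc(OCc3ccccc3)c12 | intermediate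
7 | 4-methoxyphenylboronic acid | COc1ccc(B(O)O)cc1 | starting material
8 | (2S)-5,7-bis(benzyloxy)-2-(4-methoxyphenyl)chroman-4-one | COc1ccc([C@H]2Oc3cc(OCc4ccccc4)cc(OCc4ccccc4)c3C(=O)C2)cc1 | intermediate
9 | diisopropylsilyl bis(trifluoromethanesulfonate) | CC(C)[Si](OS(=O)(=O)C(F)(F)F)(OS(=O)(=O)C(F)(F)F)C(C)C | starting material
10 | {[(2S)-5,7-bis(benzyloxy)-2-(4-methoxyphenyl)-2H-chromen-4-yl]oxy}di(propan-2-yl)silyl trifluoromethanesulfonate | COc1ccc([C@H]2Oc3cc(OCc4ccccc4)cc(OCc4ccccc4)c3C(O[Si](C(C)C)(C(C)C)OS(=O)(=O)C(F)(F)F)=C2)cc1 | intermediate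
11 | bis{[(2S)-5,7-bis(benzyloxy)-2-(4-methoxyphenyl)-2H-chromen-4-yl]oxy}di(propan-2-yl)silane | COc1ccc([C@H]2Oc3cc(OCc4ccccc4)cc(OCc4ccccc4)c3C(O[Si](C(C)C)(C(C)C)OC3=C[C@@H](c4ccc(OC)cc4)Oc4cc(OCc5ccccc5)cc(OCc5ccccc5)c34)=C2)cc1 | intermediate
12 | (2S,3R,2''S,3''R)-5,7,5'',7''-tetrakis(benzyloxy)-4',4'''-dimethoxy-3,3''-biflavanone | COc1ccc([C@H]2Oc3cc(OCc4ccccc4)cc(OCc4ccccc4)c3C(=O)[C@@H]2[C@H]2C(=O)c3c(OCc4ccccc4)cc(OCc4ccccc4)cc3O[C@@H]2c2ccc(OC)cc2)cc1 | intermediate
13 | (2S,3R,2''S,3''R)-5,7,5'',7''-tetrahydroxy-4',4'''-dimethoxy-3,3''-biflavanone | COc1ccc([C@H]2Oc3cc(O)cc(O)c3C(=O)[C@@H]2[C@H]2C(=O)c3c(O)cc(O)cc3O[C@@H]2c2ccc(OC)cc2)cc1 | intermediate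
14 | acetic anhydride | CC(=O)OC(C)=O | starting material
15 | (2S,3R,2''S,3''R)-5,7,5'',7''-tetraacetoxy-4',4'''-dimethoxy-3,3''-biflavanone | COc1ccc([C@H]2Oc3cc(OC(C)=O)cc(OC(C)=O)c3C(=O)[C@@H]2[C@H]2C(=O)c3c(OC(C)=O)cc(OC(C)=O)cc3O[C@@H]2c2ccc(OC)cc2)cc1 | intermediate
16 | (2S,3R,2''S,3''R)-5,7,5''-triacetoxy-7''-hydroxy-4',4'''-dimethoxy-3,3''-biflavanone | COc1ccc([C@H]2Oc3cc(OC(C)=O)cc(OC(C)=O)c3C(=O)[C@@H]2[C@H]2C(=O)c3c(OC(C)=O)cc(O)cc3O[C@@H]2c2ccc(OC)cc2)cc1 | intermediate
17 | methanol | CO | starting material
18 | (2S,3R,2''S,3''R)-5,7,5''-triacetoxy-7'',4',4'''-trimethoxy-3,3''-biflavanone | COc1ccc([C@H]2Oc3cc(OC(C)=O)cc(OC(C)=O)c3C(=O)[C@@H]2[C@H]2C(=O)c3c(OC(C)=O)cc(OC)cc3O[C@@H]2c2ccc(OC)cc2)cc1 | intermediate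
19 | Ruixianglangdusu B | COc1ccc([C@H]2Oc3cc(O)cc(O)c3C(=O)[C@@H]2[C@H]2C(=O)c3c(O)cc(OC)cc3O[C@@H]2c2ccc(OC)cc2)cc1 | target

**Step count**
Total step count: 11. Longest linear sequence: 11 steps (1 → 19). Two molecules of 8 meet in step 5.

**Three steps most likely to fail**

**Step 6 (oxidative coupling).** The radical cation may lose H-2 and end as the flavone, or the anisyl group may shift, before the C–C bond forms.
- The fallback makes the C3–C3'' bond first, between sp2 carbons, and sets the stereocentres afterwards. It sets out from enaminone 5.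
- I2 in CHCl3 at rt (iodocyclisation) gives 5,7-bis(benzyloxy)-3-iodo-4H-chromen-4-one F1.
- A one-pot Miyaura borylation/Suzuki homocoupling (PdCl2(dppf), B2pin2 0.55 equiv, K2CO3, dioxane, 80 °C) gives 5,5',7,7'-tetrakis(benzyloxy)-4H,4'H-[3,3'-bichromene]-4,4'-dione F2.
- A double Hayashi–Miyaura addition of 7 follows, with the catalyst of step 4 at higher loading and 40–60 °C. It attaches both anisyl groups under catalyst control (2S,2''S).
- This last addition is the weak point of the fallback, because insertion into a 3-substituted chromone is expected to be slower than for 6.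
- C3 and C3'' are formed by protonation next to a ketone and settle into the 2,3-trans arrangement. The fallback comes back to the route at 12, so 6, 8, 10 and 11 are not needed.

**Step 9 (lipase mono-deacetylation).** The bulky dimer may be a poor substrate, or the second 7-acetate may fall as fast as the first.
- The fallback drops the acetate detour and lets another enzyme class form the C–O bond directly. It sets out from tetraol 13.
- An S-adenosyl-L-methionine-dependent O-methyltransferase (flavonoid 7-O-methyltransferase type, for example recombinant naringenin 7-O-methyltransferase) is used with S-adenosyl-L-methionine (1.1 equiv). The medium is phosphate buffer pH 7.5 with 10% DMSO at 30 °C, and the reaction is stopped at the monomethyl stage by HPLC.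
- Acceptance of a biflavanone by this enzyme is untested, and this is the open question of the fallback.
- The enzyme methylates one 7-OH, and the fallback comes back to the route at 19. Unreacted 13 is recycled.

**Step 4 (asymmetric 1,4-addition).** The electron-rich chromone may react slowly while 7 protodeboronates.

**Further compounds**
F1 | step 6 | 5,7-bis(benzyloxy)-3-iodo-4H-chromen-4-one | O=c1c(I)coc2cc(OCc3ccccc3)cc(OCc3ccccc3)c12
F2 | step 6 | 5,5',7,7'-tetrakis(benzyloxy)-4H,4'H-[3,3'-bichromene]-4,4'-dione | O=c1c(-c2coc3cc(OCc4ccccc4)cc(OCc4ccccc4)c3c2=O)coc2cc(OCc3ccccc3)cc(OCc3ccccc3)c12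
F0 | step 9 | none | none
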